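The easiest step with these runs is a sum: at the last reading of a run, target and isomer of the product are added and set against the charge of starting material.

| setting | cedar | larch | elm | flask |
|---|---|---|---|---|
| starting material | 0.67 mM (fed, over 5.0 s) | 1.5 mM (fed, over 5.0 s) | 1 mM (fed, over 5.0 s) | 1.0 mM (fed, over 5.0 s) |
| reagent | 1.5 equiv | 1.5 equiv | 1.5 equiv | 1.50 equiv |
| protic impurity | 0.30 mM | 0.30 mM | 0.60 mM | 0.300 mM |
| remark | run made earlier | run made earlier | run made earlier |  |
| time |  |  |  | 4.0 min |

- cedar (time / min: starting material / %, target / %, isomer of the product / %): 0.667: 33.1, 14.5, 10.0; 1.33: 8.5, 29.2, 16.0; 2.00: 3.9, 36.0, 20.8; 2.50: 0.4, 33.7, 20.0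
- larch (time / min: starting material / %, target / %, isomer of the product / %): 0.200: 26.0, 40.2, 13.7; 0.417: 0.3, 52.3, 29.1; 1.00: 0, 50.8, 28.8; 2.50: 0.8, 51.6, 29.9
- elm (time / min: starting material / %, target / %, isomer of the product / %): 0.333: 27.5, 7.4, 6.0; 0.833: 3.9, 23.1, 10.7; 1.50: 0.9, 26.9, 12.9; 2.50: 0, 25.6, 13.7

(scatter of a reading: 1 percentage point)

- the analysis behind the earlier runs scatters by 1 percentage point, standard deviation
- the reaction counts as stopped when no species that holds the starting material changes by six tenths of a point or more over the second half of the time

- the state of affairs at 4.0 min: stopped, and by what, or still going (all of the starting material has reacted / forward and back rates have come level / the reagent has run out first / it is still moving)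
- conversion of starting material at 4.0 min
- amount of target at 4.0 min, in percent of the starting material charged
- amount of isomer of the product at 4.0 min, in percent of the starting material charged

The elm run looks nearly the same as the flask, with 1 mM of starting material, 1.5 equiv of reagent and the same feed, but it carries twice the [protic impurity]. Its last reading sums to 39.3 %, so 0.607 mM of starting material did not appear as product, close to the 0.60 mM of impurity charged. The cedar and larch runs, each with 0.30 mM of impurity, fall short, once the starting material still read is counted too, by 0.308 mM and 0.266 mM, although their charges of starting material are 0.67 mM and 1.5 mM. The loss therefore follows the impurity, mole for mole, and not the starting material. In the flask it comes to 30.0 % of the charge, and this figure, the impurity toll, charged [protic impurity] over charged [starting material], is the quantity carried forward. Elm ends low since its toll is 60.0 %, larger than the flask's, while the flask, with the same charges of starting material and reagent and 4.0 min against the 2.50 min in which elm's starting material came to read 0 %, should stop with 70.0 % as target and isomer together; that is the reckoning made here.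

The forecast says all of the starting material has reacted, with conversion 99.9 %, target 45 % and isomer of the product 25 %, on the ground that “So the protic impurity destroys starting-material-derived material 1:1, and early.”

The flask gives all of the starting material has reacted, with conversion 100 %, target 44.9 % and isomer of the product 25.1 %, together 70.0 %, beside 30.0 % of quenched substrate against the toll of 30.0 %.

    starting material + reagent + target → 2 target (k = 2.70 × 10⁵ /M²/s)
    starting material + reagent → target (k = 3.60 /M/s)
    target ⇌ isomer of the product (K = 0.560, k = 0.180 /s)
    starting material + protic impurity → quenched substrate (k = 810 /M/s)

At the end of the feed, at 0.0833 min, the flask held 23.8 % of quenched substrate against 1.24 % of target, with 20.8 % of the charge of protic impurity still there, and at 0.357 min the half-life of starting material by the path to quenched substrate is 5.4 h, longer than the 2.8 min by the plain path to target. In the flask the protic impurity, charged below the starting material and so the limiting reagent of that path, stands at 0 % of its charge at 4.00 min. The neighbour with 2.5 mM of starting material has a toll of 12.0 %, which leaves 88.0 %, and it holds 56.4 % of target and 31.6 % of isomer of the product.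

The readings were computed with made-up constants; the scatter is artificial.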